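All runs were generated by integration from invented constants; noise was put on by code.

On the list of suspects the solid Q goes to Z and Z goes to D or X, with no other step making or taking either, so [Q] + [Z] + [D] + [X] could not change, with one E counted as one D. I called that sum the Q budget, 0.0252 M; Q, charged below G, is the limiting reagent.

| flask | G | L | Q | remark | time |
|---|---|---|---|---|---|
| Monday's | 0.028 M | 7 equiv | 0.90 equiv | run made earlier |  |
| Wednesday's | 0.028 M | 11 equiv | 0.90 equiv | run made earlier |  |
| Tuesday's | 0.014 M | 5 equiv | 0.90 equiv | run made earlier |  |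
| alpha | 0.028 M | 5.00 equiv | 0.900 equiv |  | 3.0 min |
| delta | 0.028 M | 5.00 equiv | 0.900 equiv |  | 6.0 min |

| run | time / min | D / % | G / % |
|---|---|---|---|
| Monday's | 0.417 | 1.2 | 97.1 |
| Monday's | 1.33 | 4.9 | 85.8 |
| Monday's | 2.50 | 15.1 | 72.1 |
| Monday's | 4.00 | 23.0 | 54.1 |
| Wednesday's | 0.250 | 0.6 | 96.3 |
| Wednesday's | 0.667 | 0.9 | 89.6 |
| Wednesday's | 1.50 | 7.4 | 80.4 |
| Wednesday's | 4.00 | 20.2 | 51.6 |
| Tuesday's | 0.417 | 1.4 | 98.4 |
| Tuesday's | 1.33 | 6.5 | 87.5 |
| Tuesday's | 2.50 | 17.0 | 75.9 |
| Tuesday's | 4.00 | 31.6 | 59.7 |

(standard deviation of a reading: 1 percentage point)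

- percentages count the G that a species holds: one E counts as two
- D is meant together with its E
- solid, in amounts per volume of the solution: Q
- what was read earlier has a scatter of 1 percentage point, one standard deviation
- on the list of suspects stand: G + D <-> E; L + Z -> X; G + L -> J; Q <-> Z; G + Z -> D
- at the start none of Q is in solution
- in an amount of D, one E counts as one D

- which of the two there is more of at the end, alpha (D / J)
- which of the two there is more of at the end, delta (D / J)
- amount of D at the end, in percent of the G charged, alpha
- amount of D at the end, in percent of the G charged, delta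

From Monday's run I took D's rate and, with it, a ladder of clocks, shortest first:

rate of D, from 1.33 min to 4.00 min: 0.00190 M min⁻¹

lag of D, where that line meets zero: 0.607 min

half-life of G, read as first order from the last reading: 4.51 min

budget time, budget over rate: 13.3 min

Alpha's reading comes after the lag but before G's half-life. Delta's comes after that half-life, so its line might bend. The budget time is longer than delta's 6.0 min, so by my reckoning D's line stayed within the budget in both flasks, though X, unseen, draws on it too. The line gave me 16.2% for alpha and 36.6% for delta.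

Monday's G seen neither as G nor as D, taken as J and scaled to alpha's L, grew at 0.00114 M min⁻¹, which made 12.3% by alpha's reading, less than my D there, and it grew slower than D, so I expected D above J in both flasks.

The forecast also chose D and D, with 19% and 37%: “Falling G is offset by rising Z”. My alpha stands below its figure.

Alpha gave 18.4% of D and 9.23% of J; delta gave 39.2% and 14.8%.

    G + D ⇌ E, settled at all times (K = 13.6 M⁻¹)
    L + Z → X (k = 0.0225 M⁻¹ s⁻¹)
    G + L → J (k = 0.00434 M⁻¹ s⁻¹)
    Q ⇌ Z, rate k4*(cs4 - [Z]) while solid is left; crystals form when [Z] > cs4 (solubility = 26.0 mM, k = 0.00369 s⁻¹)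
    G + Z → D (k = 0.282 M⁻¹ s⁻¹)

In alpha at 1.40 min, G took Z 2.2 times as fast as L did. At 3.00 min alpha's [X] was 0.00246 M and [Z] 0.00671 M, so the budget less these and D left 43.1% of it as solid, and the solid stood at 43.1%. Alpha read at 12.0 min held 50.2% of D, [X] 0.00998 M and solid Q 0%; the budget less these leaves 0.00116 M, and [Z] stood at 0.00116 M.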